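**Retrosynthetic overview**
1. Target ⇒ ethyl 2-oxolabda-7,13E-dien-15-oate. One reduction–acetylation makes both acetate C–O bonds and the axial C2 stereocentre; the 7-ene comes from loss of a C8 tertiary alcohol and the 13E-enoate from a Horner–Wadsworth–Emmons reaction on a C13 methyl ketone.
2. Key disconnection: the C2–O bond, made by undirected C–H oxygenation of a saturated 8-hydroxy-13-ketone. The C8 hydroxyl and the C13 carbonyl deactivate ring B and the side chain, leaving C2 as the only unhindered, electron-rich CH2.
3. The 8-hydroxy-13-ketone ⇒ (5E,9E)-farnesylacetone by an enantioselective proton-initiated bicyclisation that ends in C8–O bond formation to the ketone oxygen.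
4. Ring order: rings A and B close in one cascade in the first step, together with a transient oxygen ring C (cyclic enol ether) that is hydrolysed in the same flask. No ring is formed later.

Assumption: the target is an ent-labdane (C10 methyl and C9 side chain on one face, H5 and H9 on the other, C2 acetoxy axial and cis to the C10 methyl); labdane numbering is used throughout, and (5E,9E)-farnesylacetone is bought as the single geometric isomer.

**Step 1**
Reactants: 1 (5E,9E)-farnesylacetone [(5E,9E)-6,10,14-trimethylpentadeca-5,9,13-trien-2-one]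
Product: 3 (5R,8S,9S,10R)-8-hydroxy-14,15-dinorlabdan-13-one, via ent-sclareol oxide 2 (not isolated)
Conditions: chiral IDPi Brønsted acid (imidodiphosphorimidate, the catalyst that turns homofarnesol into ambrox, 3 mol%, as whichever enantiomer furnishes the drawn configuration of 2), (CF3)3COH, −20 → 0 °C; then 1 M aq. HCl, THF, 23 °C; recrystallise to raise the enantiomeric ratio
Reagents that add atoms: water, O
Why: Proposed new method: the confined chiral acid protonates the terminal isopropylidene of chair–chair folded 1 inside its pocket, the two E-alkenes add anti (Stork–Eschenmoser) so that rings A and B close in one cascade and C5, C9 and C10 are set as one enantiomer of the trans-decalin, and the C8 cation is captured by the ketone oxygen (equatorial C8–O bond, oxocarbenium then enol ether 2), which dilute acid hydrolyses to 3; the closest known reactions are the IDPi-catalysed cyclisation of homofarnesol to ambrox (hydroxyl termination) and the superacid cyclisation of farnesylacetone to racemic sclareol oxide, and what is new is carbonyl-oxygen termination under chiral Brønsted acid control.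

**Step 2**
Reactants: 3 (5R,8S,9S,10R)-8-hydroxy-14,15-dinorlabdan-13-one
Product: 4 (5R,8S,9S,10R)-8-hydroxy-14,15-dinorlabdane-2,13-dione
Conditions: quinuclidine (1 equiv), Me4NBF4, (CF3)2CHOH (10 equiv), MeCN, O2 (1 atm), RVC anode, Ni-foam cathode, constant current, 23 °C
Reagents that add atoms: dioxygen, O=O
Why: Undirected aliphatic C–H oxidation by mediated electrochemical hydrogen-atom abstraction: the quinuclidinium radical cation takes hydrogen from C2, the only ring-A methylene not next to a quaternary carbon, while ring B and the side chain are deactivated by the C8 hydroxyl and the ketone, and O2 trapping gives the ketone, the same C2 selectivity as established for sclareolide; no stereocentre is created.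

**Step 3**
Reactants: 4 (5R,8S,9S,10R)-8-hydroxy-14,15-dinorlabdane-2,13-dione; 5 triethyl phosphonoacetate
Product: 6 ethyl (5R,8S,9S,10R,13E)-8-hydroxy-2-oxolabd-13-en-15-oate
Conditions: NaH (1.25 equiv), 5 (1.3 equiv), THF, 0 → 45 °C; chromatography
Reagents that add atoms: triethyl phosphonoacetate, CCOC(=O)CP(=O)(OCC)OCC
Why: Horner–Wadsworth–Emmons olefination: the open methyl ketone reacts while the C2 carbonyl is spared because its tetrahedral adducts would carry a substituent syn-axial to the methyls on C4 and C10, and reversible addition gives mainly the E-enoate (about 6:1, the Z isomer is removed by chromatography).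

**Step 4**
Reactants: 6 ethyl (5R,8S,9S,10R,13E)-8-hydroxy-2-oxolabd-13-en-15-oate
Product: 7 ethyl (5R,9R,10R,13E)-2-oxolabda-7,13-dien-15-oate
Conditions: TsOH·H2O (10 mol%), benzene, 80 °C, Dean–Stark, 1–2 h
Reagents that add atoms: none
Why: Acid-catalysed E1 dehydration of the tertiary alcohol: the C8 cation loses the axial C7 proton and any exocyclic isomer is re-protonated and funnelled to the trisubstituted ring alkene (Saytzeff), with C5, C9 and C10 untouched.

**Step 5**
Reactants: 7 ethyl (5R,9R,10R,13E)-2-oxolabda-7,13-dien-15-oate; 8 acetic anhydride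
Product: 10 (2S,5R,9R,10R,13E)-labda-7,13-diene-2,15-diyl diacetate (target), via diol 9 (not isolated)
Conditions: i-Bu2AlH (3.5 equiv), CH2Cl2, −78 → 0 °C; then pyridine, DMAP (0.3 equiv), 8 (excess), 0 → 40 °C; aq. KNaC4H4O6 work-up
Reagents that add atoms: acetic anhydride, CC(=O)OC(C)=O
Why: Reductive acetylation: i-Bu2AlH reduces the enoate 1,2 to the allylic alcohol and the C2 ketone by equatorial hydride delivery (the axial path is blocked by the syn-axial methyls on C4 and C10), which sets C2 as the axial 2S alcohol cis to the C10 methyl, and DMAP-catalysed acylation of both aluminium alkoxides in the flask gives the diacetate.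

**Compound list**
1 | (5E,9E)-6,10,14-trimethylpentadeca-5,9,13-trien-2-one ((E,E)-farnesylacetone) | CC(=O)CC/C=C(\C)CC/C=C(\C)CCC=C(C)C | starting material
2 | ent-sclareol oxide, (4aS,6aR,10aR,10bS)-3,4a,7,7,10a-pentamethyl-4a,5,6,6a,7,8,9,10,10a,10b-decahydro-1H-benzo[f]chromene (8,13-epoxy-14,15-dinorlabd-12-ene, mirror image of the natural series) | CC1=CC[C@@H]2[C@@](C)(O1)CC[C@@H]3C(C)(C)CCC[C@@]23C | intermediate (not isolated)
3 | (5R,8S,9S,10R)-8-hydroxy-14,15-dinorlabdan-13-one, 4-[(1S,2S,4aR,8aR)-2-hydroxy-2,5,5,8a-tetramethyldecahydronaphthalen-1-yl]butan-2-one (trans-decalin, C8 hydroxyl equatorial, C8 methyl cis to C10 methyl) | CC(=O)CC[C@@H]1[C@@](C)(O)CC[C@@H]2C(C)(C)CCC[C@@]12C | intermediate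
4 | (5R,8S,9S,10R)-8-hydroxy-14,15-dinorlabdane-2,13-dione, 4-[(1S,2S,4aR,8aR)-2-hydroxy-2,5,5,8a-tetramethyl-7-oxodecahydronaphthalen-1-yl]butan-2-one | CC(=O)CC[C@@H]1[C@@](C)(O)CC[C@@H]2C(C)(C)CC(=O)C[C@@]12C | intermediate
5 | triethyl phosphonoacetate | CCOC(=O)CP(=O)(OCC)OCC | starting material
6 | ethyl (5R,8S,9S,10R,13E)-8-hydroxy-2-oxolabd-13-en-15-oate, ethyl (2E)-5-[(1S,2S,4aR,8aR)-2-hydroxy-2,5,5,8a-tetramethyl-7-oxodecahydronaphthalen-1-yl]-3-methylpent-2-enoate | CCOC(=O)/C=C(\C)CC[C@@H]1[C@@](C)(O)CC[C@@H]2C(C)(C)CC(=O)C[C@@]12C | intermediate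
7 | ethyl (5R,9R,10R,13E)-2-oxolabda-7,13-dien-15-oate, ethyl (2E)-5-[(1R,4aR,8aR)-2,5,5,8a-tetramethyl-7-oxo-1,4,4a,5,6,7,8,8a-octahydronaphthalen-1-yl]-3-methylpent-2-enoate | CCOC(=O)/C=C(\C)CC[C@@H]1C(C)=CC[C@@H]2C(C)(C)CC(=O)C[C@@]12C | intermediate
8 | acetic anhydride | CC(=O)OC(C)=O | starting material
9 | (2S,5R,9R,10R,13E)-labda-7,13-diene-2,15-diol (axial 2-OH cis to the C10 methyl; present in the flask as its aluminium alkoxide) | OC/C=C(\C)CC[C@@H]1C(C)=CC[C@@H]2C(C)(C)C[C@H](O)C[C@@]12C | intermediate (not isolated)
10 | (2S,5R,9R,10R,13E)-labda-7,13-diene-2,15-diyl diacetate, (2E)-5-[(1R,4aR,7S,8aR)-7-acetyloxy-2,5,5,8a-tetramethyl-1,4,4a,5,6,7,8,8a-octahydronaphthalen-1-yl]-3-methylpent-2-en-1-yl acetate | CC(=O)OC/C=C(\C)CC[C@@H]1C(C)=CC[C@@H]2C(C)(C)C[C@H](OC(C)=O)C[C@@]12C | target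

**Step count and risks**
Total steps: 5. Longest linear sequence: 5 (from 1).

The three steps most likely to fail:

Step 1 (the new cyclisation). The risks are that the basic carbonyl or enol ether ties up the catalyst, that the cascade stalls at the monocycle, or that the enantiomeric ratio is too low. The fallback uses known chemistry only and sets out from 1. The classical superacid cyclisation (FSO3H, 2-nitropropane, −78 °C) gives racemic sclareol oxide, that is 2 together with its mirror image (4aR,6aS,10aS,10bR)-sclareol oxide F1. Dilute aqueous HCl in THF opens both to the racemic hydroxy ketone, that is 3 together with its mirror image (5S,8R,9R,10S)-8-hydroxy-14,15-dinorlabdan-13-one F2. Preparative chiral SFC then gives 3 as the single enantiomer; the unwanted peak is identified with an authentic sample made by the known KMnO4 degradation of natural sclareol. The fallback comes back to the route at 3.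

Step 2 (C–H oxygenation). The risks are a competing C3 ketone, over-oxidation, and loss of material through the hemiketal/enol ether manifold. The fallback sets out from 3 and switches to a shape-selective metal-oxo hydroxylation that stops at the alcohol. Mn(CF3SO3)2(TIPSmcp) (1 mol%; TIPSmcp = N,N′-dimethyl-N,N′-bis[(5-triisopropylsilylpyridin-2-yl)methyl]cyclohexane-1,2-diamine) with H2O2 and AcOH in (CF3)2CHOH at 0 °C gives the equatorial C2 alcohol (2R,5R,8S,9S,10R)-2,8-dihydroxy-14,15-dinorlabdan-13-one F3; the fluorinated alcohol hydrogen-bonds to the product and prevents further oxidation. F3 is separated from its C3 isomer and oxidised with Dess–Martin periodinane in CH2Cl2 to 4. The fallback comes back to the route at 4.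

Step 4 (dehydration). The risks are 8(17)- and 8(9)-ene isomers and acid-promoted oxa-Michael closure of the C8 hydroxyl onto the enoate. The fallback sets out from 6 and forms the alkene in two regiocontrolled stages. SOCl2 in pyridine/CH2Cl2 at −78 °C (E2; the equatorial chlorosulfite has an anti-periplanar hydrogen only on the freely rotating C17 methyl) gives the exocyclic alkene ethyl (5R,9R,10R,13E)-2-oxolabda-8(17),13-dien-15-oate F4. Brief heating with aqueous hydriodic acid in benzene at 80 °C, the classical exo-to-endo isomerisation of labd-8(17)-enes, moves the double bond into the ring to give 7. The fallback comes back to the route at 7.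

**Further compounds**
F1 | step 1 | (4aR,6aS,10aS,10bR)-sclareol oxide (mirror image of 2, formed 1:1 with 2 as the racemate) | CC1=CC[C@H]2[C@](C)(O1)CC[C@H]3C(C)(C)CCC[C@]23C
F2 | step 1 | (5S,8R,9R,10S)-8-hydroxy-14,15-dinorlabdan-13-one (mirror image of 3, formed 1:1 with 3 and removed by chiral SFC) | CC(=O)CC[C@H]1[C@](C)(O)CC[C@H]2C(C)(C)CCC[C@]12C
F3 | step 2 | (2R,5R,8S,9S,10R)-2,8-dihydroxy-14,15-dinorlabdan-13-one (equatorial 2-OH) | CC(=O)CC[C@@H]1[C@@](C)(O)CC[C@@H]2C(C)(C)C[C@@H](O)C[C@@]12C
F4 | step 4 | ethyl (5R,9R,10R,13E)-2-oxolabda-8(17),13-dien-15-oate | CCOC(=O)/C=C(\C)CC[C@@H]1C(=C)CC[C@@H]2C(C)(C)CC(=O)C[C@@]12C
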